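Each Q that reacts with E makes one J and one G, and each Z.G removes one G along with a Z that came from a J, so free G equals J plus Z at every moment.

    Q + E → J + G (k1 = 2.2 L mol⁻¹ s⁻¹, Ea1 = 75.0 kJ mol⁻¹)
    Z + G → Z.G (k2 = 5.6 L mol⁻¹ s⁻¹, Ea2 = 51.0 kJ mol⁻¹)
    J → Z (k3 = 0.070 s⁻¹, Ea3 = 102 kJ mol⁻¹)
    Q + L → Q.L (k4 = 0.45 L mol⁻¹ s⁻¹, Ea4 = 69.0 kJ mol⁻¹)
    (constants at 110 °C)

| flask | Q | E | L | temperature | time | remark |
|---|---|---|---|---|---|---|
| delta | 0.10 M | 5.00 equiv | 0.0200 M | 110 °C | 8.0 s |  |
| epsilon | 0.10 M | 5.00 equiv | 0.0200 M | 125 °C | 8.0 s |  |
| eta | 0.10 M | 5.00 equiv | 0.0200 M |  | 8.0 s | at 125 °C until 1.5 s, from then on at 110 °C |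

* the flask with the highest amount of Z, in percent of the Q charged ("all alike" if they lie within 1.5 percentage points) (delta / epsilon / eta / all alike)
* final Z, as a percentage of the Q charged, in delta
* final Z, as a percentage of the Q charged, in epsilon
* final Z, as a percentage of the Q charged, in eta

- at 110 °C the constants are as listed, elsewhere as the activation energies make them

We build the flask up from the main step. E starts at 0.500 M and we hold it there, so in delta Q falls pseudo-first-order with a lifetime of 0.909 s, much shorter than the 8.0 s of the run. L competes at 0.00900 s⁻¹ per Q against 1.10 s⁻¹ for E, so it takes hardly any of the Q in delta, and we drop it.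

Now add J → Z. Capture consumes Z, not J, so the loss of J integrates in closed form: we let J decay exponentially from its birth, taken as 0.909 s after the start, which by this reckoning leaves 0.0609 M of J at the end of delta.

Last comes capture. Z is made in proportion to J and lost in proportion to Z times G, and with the invariant the two rates balance at Z = K·J/(J + Z). Here K is the ratio of the rate constant of J → Z to that of capture, 0.0125 M at 110 °C, and we call it the capture ceiling: a concentration that balanced Z stays below, since J/(J + Z) is under one. In delta, solving this quadratic gives 0.0106 M, which is 10.6% of the Q charged.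

Heat enters simply. 102 kJ mol⁻¹ is twice 51.0 kJ mol⁻¹, so J → Z speeds up by the square of capture's factor 1.8, reaching 0.234 s⁻¹, and the ceiling at 125 °C rises to 0.0228 M. The lifetime of Q there shrinks to 0.374 s. By this reckoning epsilon ends with 0.0168 M of J and a balance of 0.0129 M, or 12.9%. Eta decays J hot until 1.5 s and cold afterwards, which leaves 0.0488 M under the cold ceiling and a balance of 0.0103 M, or 10.3%. We therefore commit to epsilon as highest.

The forecast gives epsilon, with 11% in delta, 14.5% in epsilon and 12.5% in eta, on the ground that “Heat speeds J → Z more than it speeds capture”, and its epsilon stands 1.6 percentage points and its eta 2.2 points above ours.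

The simulation gives epsilon, with 10.6% in delta, 14.5% in epsilon and 10.7% in eta, so our delta stands and our epsilon falls 1.6 points short. In eta at 8.00 s, Z is made at 0.963 of the rate at which it is used, so it sits near its balance and is still falling. The ceiling reads eta's hot start too: Z stood at 13.4% at the change of temperature, above the 12.5% ceiling of 110 °C, and came down from there. In the neighbour of eta with 0.25 M of Q, the ceiling of 110 °C is the same concentration, so it is 5.00% of the Q charged there; that flask gives 4.59%.

Its constants are made up; the flask was simulated.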